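Halimane numbering is used (ring A: C1–C5, C10; C4 = CMe2, C5 = fusion CH; ring B: C5–C10). In ring A the C1=C10 double bond is allylic to C5, which carries the quaternary C4; with one geminal methyl raised to a carboxyl, C1=C10–C5–C4–CO2H is the retron of an ester-enolate Claisen rearrangement. Ring A is therefore closed at C4–C5 by Ireland–Claisen rearrangement of a δ-lactone whose carbinol carbon C1 hangs on cyclohexene ring B: one operation turns the lactone ring into the carbocycle, forms C4–C5, moves the alkene from C5=C10 to C1=C10 and relays the C1 configuration to C5. The side chain follows by metathesis, auxiliary-controlled allylation and B-alkyl Suzuki coupling.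

Key step: step 6

Remark: further locants are C8 (ring-B CH bearing the secondary methyl), C9 (quaternary ring-B carbon), C11–C12 (ethylene link) and C13 (side-chain stereocentre); the target is taken as the free hydrogen sulfate as drawn, released from its pyridinium salt by proton exchange. Compounds 10–13 are mixtures of epimers at the future C4, which is of no consequence because that centre is enolised in step 6.

Step 1
Reactants: 1 2-iodocyclohex-2-en-1-one; 2 allyltributylstannane
Product: 3 2-allylcyclohex-2-en-1-one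
Conditions: Pd2(dba)3 (2.5 mol %), AsPh3, CuI, NMP, 25 → 50 °C
Reagents that add atoms: none
Why: Stille coupling of an α-iodoenone, in which oxidative addition into the C(sp2)–I bond and allyl transfer from tin should give the 2-allyl enone without touching the enone.

Step 2
Reactants: 3 2-allylcyclohex-2-en-1-one
Product: 5 (2R,3R)-2-allyl-2,3-dimethylcyclohexan-1-one, via magnesium enolate 4 (not isolated)
Conditions: MeMgBr, Cu(OTf)2 (3 mol %), chiral C2-symmetric imidazolinium chloride (NHC precursor, 4 mol %, the antipode that gives the 3R adduct), Et2O, −30 °C; then MeI, DMPU, −30 → 0 °C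
Reagents that add atoms: methylmagnesium bromide C[Mg]Br; iodomethane CI
Why: Copper-catalysed asymmetric conjugate addition to a 2-substituted cyclic enone sets C8 under ligand control, and C-methylation of the regio-defined magnesium enolate anti to the pseudoaxial C8 methyl (A(1,2) strain) should set C9 with its methyl trans to the C8 methyl and the allyl group cis to it.

Step 3
Reactants: 5 (2R,3R)-2-allyl-2,3-dimethylcyclohexan-1-one; 6 2,4,6-triisopropylbenzenesulfonohydrazide
Product: 7 N'-[(1E,2R,3R)-2-allyl-2,3-dimethylcyclohexylidene]-2,4,6-triisopropylbenzenesulfonohydrazide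
Conditions: conc. HCl (cat.), THF, 25 °C
Reagents that add atoms: none
Why: Hydrazone condensation, which should place the sulfonamide nitrogen anti to the quaternary carbon and thus syn to the only α-methylene, as the Shapiro reaction requires.

Step 4
Reactants: 7 N'-[(1E,2R,3R)-2-allyl-2,3-dimethylcyclohexylidene]-2,4,6-triisopropylbenzenesulfonohydrazide; 8 2-methylglutaric anhydride
Product: 11 methyl 5-[(5R,6R)-6-allyl-5,6-dimethylcyclohex-1-en-1-yl]-2-methyl-5-oxopentanoate, via vinyllithium 9 (not isolated), via keto acid 10 (not isolated)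
Conditions: n-BuLi (2.2 equiv), THF, −78 → 0 °C; then added to 8, THF, −78 °C; aqueous work-up at pH 4–5; then MeI, K2CO3, DMF, 25 °C
Reagents that add atoms: iodomethane CI
Why: Shapiro reaction (syn deprotonation at the single α-CH2, loss of sulfinate and N2) gives the C10 vinyllithium, which should open the anhydride at the carbonyl remote from the methyl group to a keto carboxylate that is O-methylated.

Step 5
Reactants: 11 methyl 5-[(5R,6R)-6-allyl-5,6-dimethylcyclohex-1-en-1-yl]-2-methyl-5-oxopentanoate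
Product: 13 (6R)-6-[(5R,6R)-6-allyl-5,6-dimethylcyclohex-1-en-1-yl]-3-methyloxan-2-one, via hydroxy ester 12 (not isolated)
Conditions: (S)-2-methyl-CBS-oxazaborolidine (20 mol %), catecholborane, toluene, −78 °C; then PPTS (cat.), toluene, 60 °C
Reagents that add atoms: none
Why: Corey–Bakshi–Shibata reduction of the enone carbonyl, with the branched alkenyl group as the large substituent, should give the (R)-carbinol C1 under reagent control (catecholborane spares the terminal alkene and the ester), and the δ-hydroxy ester lactonises under mild acid.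

Step 6
Reactants: 13 (6R)-6-[(5R,6R)-6-allyl-5,6-dimethylcyclohex-1-en-1-yl]-3-methyloxan-2-one
Product: 16 (1S,5R,6R,8aR)-5-allyl-1,5,6-trimethyl-1,2,3,5,6,7,8,8a-octahydronaphthalene-1-carboxylic acid, via silyl ketene acetal 14 (not isolated), via silyl ester 15 (not isolated)
Conditions: LDA, TMSCl/Et3N, THF, −78 °C; then toluene, 110 °C; then 1 M HCl, THF, 25 °C
Reagents that add atoms: none
Why: Ireland–Claisen rearrangement of a lactone enolate, a known route from 6-alkenyl lactones to cycloalkenecarboxylic acids: LDA removes the only α-hydrogen (C4–H), O-silylation gives ketene acetal 14, and its [3,3] shift breaks C1–O and forms C4–C5 while the ring-B alkene C5=C10 moves to C1=C10, leaving silyl ester 15. Ring A (C1, C2, C3, C4, C5, C10) closes in a six-membered mode in which the lactone carbons C2–C3–C4 and the whole allyl unit C1–C10–C5 become ring members, the lactone ring enforcing a boat-like bicyclo[2.2.2] transition state. C5 is set by suprafacial 1,3-chirality transfer from C1: because C2 must lie cis to C5 in ring A, the (R)-carbinol oxygen leaves and C4 arrives on the same face, the one that carries the C9 methyl and lies opposite the pseudoaxial C9 allyl group, which should give 5-H trans to the C9 methyl. C4 is fixed by the same bicyclic geometry (carboxyl on the face the oxygen left) and becomes non-stereogenic in step 9. The step needs the new alkene at C1=C10 with no C5=C10 isomer, which the sigmatropic mechanism guarantees, and it needs rearrangement to outrun ionisation of the allylic C1–O bond, which the neutral amine-buffered medium should secure.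

Step 7
Reactants: 16 (1S,5R,6R,8aR)-5-allyl-1,5,6-trimethyl-1,2,3,5,6,7,8,8a-octahydronaphthalene-1-carboxylic acid
Product: 17 [(1S,5R,6R,8aR)-5-allyl-1,5,6-trimethyl-1,2,3,5,6,7,8,8a-octahydronaphthalen-1-yl]methanol
Conditions: LiAlH4, THF, 0 → 65 °C
Reagents that add atoms: none
Why: Hydride reduction of the hindered carboxylic acid to the neopentyl-type primary alcohol, with both alkenes inert.

Step 8
Reactants: 17 [(1S,5R,6R,8aR)-5-allyl-1,5,6-trimethyl-1,2,3,5,6,7,8,8a-octahydronaphthalen-1-yl]methanol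
Product: 18 (1S,5R,6R,8aR)-5-allyl-1,5,6-trimethyl-1,2,3,5,6,7,8,8a-octahydronaphthalene-1-carbaldehyde
Conditions: Dess–Martin periodinane, CH2Cl2, 25 °C
Reagents that add atoms: none
Why: Dess–Martin oxidation of the primary alcohol to a non-enolisable aldehyde that cannot epimerise or over-oxidise.

Step 9
Reactants: 18 (1S,5R,6R,8aR)-5-allyl-1,5,6-trimethyl-1,2,3,5,6,7,8,8a-octahydronaphthalene-1-carbaldehyde
Product: 20 (1R,2R,4aS)-1-allyl-1,2,5,5-tetramethyl-1,2,3,4,4a,5,6,7-octahydronaphthalene, via hydrazone 19 (not isolated)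
Conditions: N2H4·H2O, KOH, diethylene glycol, 130 → 200 °C, under N2
Reagents that add atoms: none
Why: Wolff–Kishner reduction (Huang-Minlon procedure) turns the formyl group into the second C4 methyl, and the unconjugated alkenes should survive because hydroxide cannot deprotonate their allylic positions.

Step 10
Reactants: 21 (4R)-4-benzyl-1,3-oxazolidin-2-one; 22 acryloyl chloride
Product: 24 (4R)-3-acryloyl-4-benzyl-1,3-oxazolidin-2-one, via magnesium amide 23 (not isolated)
Conditions: MeMgBr, THF, 0 °C; then 22, −78 → 0 °C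
Reagents that add atoms: none
Why: N-acylation of the bromomagnesium salt of the oxazolidinone, a counter-ion that suppresses anionic polymerisation of the acrylamide product.

Step 11
Reactants: 20 (1R,2R,4aS)-1-allyl-1,2,5,5-tetramethyl-1,2,3,4,4a,5,6,7-octahydronaphthalene; 24 (4R)-3-acryloyl-4-benzyl-1,3-oxazolidin-2-one
Product: 25 (4R)-4-benzyl-3-{(2E)-4-[(1R,2R,4aS)-1,2,5,5-tetramethyl-1,2,3,4,4a,5,6,7-octahydronaphthalen-1-yl]but-2-enoyl}-1,3-oxazolidin-2-one
Conditions: second-generation Grubbs catalyst RuCl2(=CHPh)(H2IMes)(PCy3) (5 mol %), CH2Cl2, 40 °C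
Reagents that add atoms: none
Why: Olefin cross-metathesis of the terminal allyl alkene and the electron-poor acrylimide should give the E-enoyl imide, the hindered trisubstituted C1=C10 alkene being inert to the carbene.

Step 12
Reactants: 25 (4R)-4-benzyl-3-{(2E)-4-[(1R,2R,4aS)-1,2,5,5-tetramethyl-1,2,3,4,4a,5,6,7-octahydronaphthalen-1-yl]but-2-enoyl}-1,3-oxazolidin-2-one
Product: 26 (4R)-4-benzyl-3-{4-[(1R,2R,4aS)-1,2,5,5-tetramethyl-1,2,3,4,4a,5,6,7-octahydronaphthalen-1-yl]butanoyl}-1,3-oxazolidin-2-one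
Conditions: H2 (1 atm), RhCl(PPh3)3 (10 mol %), benzene, 25 °C
Reagents that add atoms: none
Why: Homogeneous hydrogenation with Wilkinson's catalyst is selective for the unhindered 1,2-disubstituted conjugated alkene, and the trisubstituted C1=C10 alkene next to the quaternary C9 should not bind rhodium.

Step 13
Reactants: 26 (4R)-4-benzyl-3-{4-[(1R,2R,4aS)-1,2,5,5-tetramethyl-1,2,3,4,4a,5,6,7-octahydronaphthalen-1-yl]butanoyl}-1,3-oxazolidin-2-one
Product: 28 (4R)-4-benzyl-3-[(2S)-2-{2-[(1R,2R,4aS)-1,2,5,5-tetramethyl-1,2,3,4,4a,5,6,7-octahydronaphthalen-1-yl]ethyl}pent-4-enoyl]-1,3-oxazolidin-2-one, via sodium enolate 27 (not isolated)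
Conditions: NaHMDS, THF, −78 °C; then allyl iodide, −78 → −40 °C
Reagents that add atoms: allyl iodide C=CCI
Why: Evans asymmetric alkylation, in which the chelated Z-enolate is allylated on the face opposite the benzyl group of the (R)-auxiliary, should set C13 in the configuration of the target.

Step 14
Reactants: 28 (4R)-4-benzyl-3-[(2S)-2-{2-[(1R,2R,4aS)-1,2,5,5-tetramethyl-1,2,3,4,4a,5,6,7-octahydronaphthalen-1-yl]ethyl}pent-4-enoyl]-1,3-oxazolidin-2-one
Product: 29 (2S)-2-{2-[(1R,2R,4aS)-1,2,5,5-tetramethyl-1,2,3,4,4a,5,6,7-octahydronaphthalen-1-yl]ethyl}pent-4-en-1-ol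
Conditions: LiBH4, H2O (1 equiv), Et2O, 0 °C
Reagents that add atoms: none
Why: Reductive cleavage of the N-acyl oxazolidinone by borohydride gives the primary alcohol without epimerising C13 and releases the auxiliary for recovery.

Step 15
Reactants: 30 3-methylbutan-1-amine; 31 2,5-dimethoxy-2,5-dihydrofuran
Product: 32 1-(3-methylbutyl)-1,5-dihydro-2H-pyrrol-2-one
Conditions: 0.1 M aq. HCl, 25 °C; then NaHCO3
Reagents that add atoms: none
Why: Acid hydrolysis of the bis-acetal to the 1,4-dialdehyde, condensation with the primary amine and prototropic isomerisation is the known one-step route from this dihydrofuran to N-substituted 1,5-dihydropyrrol-2-ones.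

Step 16
Reactants: 32 1-(3-methylbutyl)-1,5-dihydro-2H-pyrrol-2-one
Product: 34 3-bromo-1-(3-methylbutyl)-1,5-dihydro-2H-pyrrol-2-one, via dibromide 33 (not isolated)
Conditions: Br2, CH2Cl2, 0 °C; then Et3N, 0 → 25 °C
Reagents that add atoms: bromine BrBr
Why: Bromine addition to the conjugated alkene followed by E1cB loss of HBr (acidic α-hydrogen, β-bromide leaving) is the standard α-bromination of an unsaturated lactam.

Step 17
Reactants: 29 (2S)-2-{2-[(1R,2R,4aS)-1,2,5,5-tetramethyl-1,2,3,4,4a,5,6,7-octahydronaphthalen-1-yl]ethyl}pent-4-en-1-ol; 34 3-bromo-1-(3-methylbutyl)-1,5-dihydro-2H-pyrrol-2-one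
Product: 36 3-{(4R)-4-(hydroxymethyl)-6-[(1R,2R,4aS)-1,2,5,5-tetramethyl-1,2,3,4,4a,5,6,7-octahydronaphthalen-1-yl]hexyl}-1-(3-methylbutyl)-1,5-dihydro-2H-pyrrol-2-one, via alkylborane 35 (not isolated)
Conditions: 9-BBN-H (2.5 equiv), THF, 0 → 25 °C; then 34, PdCl2(dppf) (5 mol %), AsPh3, Cs2CO3, DMF/H2O, 25 → 50 °C
Reagents that add atoms: none
Why: Anti-Markovnikov hydroboration by 9-BBN-H is selective for the terminal alkene over C1=C10 (the hydroxyl is masked in the flask as its borinate), and B-alkyl Suzuki–Miyaura coupling of the primary alkylborane with the α-bromo unsaturated lactam forms the C16–C17 bond.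

Step 18
Reactants: 36 3-{(4R)-4-(hydroxymethyl)-6-[(1R,2R,4aS)-1,2,5,5-tetramethyl-1,2,3,4,4a,5,6,7-octahydronaphthalen-1-yl]hexyl}-1-(3-methylbutyl)-1,5-dihydro-2H-pyrrol-2-one
Product: 38 (2R)-2-{2-[(1R,2R,4aS)-1,2,5,5-tetramethyl-1,2,3,4,4a,5,6,7-octahydronaphthalen-1-yl]ethyl}-5-[1-(3-methylbutyl)-2-oxo-2,5-dihydro-1H-pyrrol-3-yl]pentyl hydrogen sulfate, via pyridinium sulfate 37 (not isolated)
Conditions: SO3·pyridine, pyridine, 25 °C; then sulfonic acid resin (H+ form), MeOH/H2O, 0 °C, immediate lyophilisation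
Reagents that add atoms: sulfur trioxide–pyridine complex [O-]S(=O)(=O)[n+]1ccccc1
Why: O-sulfation of the only hydroxyl group by the SO3–amine complex leaves the lactam and both alkenes untouched, and brief cold proton exchange should release the hydrogen sulfate.

Compound list
1 | 2-iodocyclohex-2-en-1-one | O=C1CCCC=C1I | starting material
2 | allyltributylstannane | C=CC[Sn](CCCC)(CCCC)CCCC | starting material
3 | 2-allylcyclohex-2-en-1-one | C=CCC1=CCCCC1=O | intermediate
4 | bromomagnesium (3R)-2-allyl-3-methylcyclohex-1-en-1-olate | C=CCC1=C(O[Mg]Br)CCC[C@H]1C | intermediate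
5 | (2R,3R)-2-allyl-2,3-dimethylcyclohexan-1-one | C=CC[C@@]1(C)C(=O)CCC[C@H]1C | intermediate
6 | 2,4,6-triisopropylbenzenesulfonohydrazide | CC(C)c1cc(C(C)C)c(S(=O)(=O)NN)c(C(C)C)c1 | starting material
7 | N'-[(1E,2R,3R)-2-allyl-2,3-dimethylcyclohexylidene]-2,4,6-triisopropylbenzenesulfonohydrazide | C=CC[C@@]1(C)/C(=N/NS(=O)(=O)c2c(C(C)C)cc(C(C)C)cc2C(C)C)CCC[C@H]1C | intermediate
8 | 2-methylglutaric anhydride (3-methyloxane-2,6-dione, racemic) | CC1CCC(=O)OC1=O | starting material
9 | [(5R,6R)-6-allyl-5,6-dimethylcyclohex-1-en-1-yl]lithium | C=CC[C@@]1(C)C([Li])=CCC[C@H]1C | intermediate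
10 | 5-[(5R,6R)-6-allyl-5,6-dimethylcyclohex-1-en-1-yl]-2-methyl-5-oxopentanoic acid (C2 epimers) | C=CC[C@@]1(C)C(C(=O)CCC(C)C(=O)O)=CCC[C@H]1C | intermediate
11 | methyl 5-[(5R,6R)-6-allyl-5,6-dimethylcyclohex-1-en-1-yl]-2-methyl-5-oxopentanoate (C2 epimers) | C=CC[C@@]1(C)C(C(=O)CCC(C)C(=O)OC)=CCC[C@H]1C | intermediate
12 | methyl (5R)-5-[(5R,6R)-6-allyl-5,6-dimethylcyclohex-1-en-1-yl]-5-hydroxy-2-methylpentanoate (C2 epimers) | C=CC[C@@]1(C)C([C@H](O)CCC(C)C(=O)OC)=CCC[C@H]1C | intermediate
13 | (6R)-6-[(5R,6R)-6-allyl-5,6-dimethylcyclohex-1-en-1-yl]-3-methyloxan-2-one (C3 epimers) | C=CC[C@@]1(C)C([C@H]2CCC(C)C(=O)O2)=CCC[C@H]1C | intermediate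
14 | {[(2R)-2-[(5R,6R)-6-allyl-5,6-dimethylcyclohex-1-en-1-yl]-5-methyl-3,4-dihydro-2H-pyran-6-yl]oxy}trimethylsilane | C=CC[C@@]1(C)C([C@H]2CCC(C)=C(O[Si](C)(C)C)O2)=CCC[C@H]1C | intermediate
15 | trimethylsilyl (1S,5R,6R,8aR)-5-allyl-1,5,6-trimethyl-1,2,3,5,6,7,8,8a-octahydronaphthalene-1-carboxylate | C=CC[C@@]1(C)C2=CCC[C@](C)(C(=O)O[Si](C)(C)C)[C@@H]2CC[C@H]1C | intermediate
16 | (1S,5R,6R,8aR)-5-allyl-1,5,6-trimethyl-1,2,3,5,6,7,8,8a-octahydronaphthalene-1-carboxylic acid | C=CC[C@@]1(C)C2=CCC[C@](C)(C(=O)O)[C@@H]2CC[C@H]1C | intermediate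
17 | [(1S,5R,6R,8aR)-5-allyl-1,5,6-trimethyl-1,2,3,5,6,7,8,8a-octahydronaphthalen-1-yl]methanol | C=CC[C@@]1(C)C2=CCC[C@](C)(CO)[C@@H]2CC[C@H]1C | intermediate
18 | (1S,5R,6R,8aR)-5-allyl-1,5,6-trimethyl-1,2,3,5,6,7,8,8a-octahydronaphthalene-1-carbaldehyde | C=CC[C@@]1(C)C2=CCC[C@](C)(C=O)[C@@H]2CC[C@H]1C | intermediate
19 | hydrazone of aldehyde 18 | C=CC[C@@]1(C)C2=CCC[C@](C)(C=NN)[C@@H]2CC[C@H]1C | intermediate
20 | (1R,2R,4aS)-1-allyl-1,2,5,5-tetramethyl-1,2,3,4,4a,5,6,7-octahydronaphthalene | C=CC[C@@]1(C)C2=CCCC(C)(C)[C@@H]2CC[C@H]1C | intermediate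
21 | (4R)-4-benzyl-1,3-oxazolidin-2-one | O=C1N[C@H](Cc2ccccc2)CO1 | starting material
22 | acryloyl chloride | C=CC(Cl)=O | starting material
23 | bromomagnesium salt of (4R)-4-benzyl-1,3-oxazolidin-2-one (N-magnesiated) | Br[Mg]N1[C@H](Cc2ccccc2)COC1=O | intermediate
24 | (4R)-3-acryloyl-4-benzyl-1,3-oxazolidin-2-one | C=CC(=O)N1[C@H](Cc2ccccc2)COC1=O | intermediate
25 | (4R)-4-benzyl-3-{(2E)-4-[(1R,2R,4aS)-1,2,5,5-tetramethyl-1,2,3,4,4a,5,6,7-octahydronaphthalen-1-yl]but-2-enoyl}-1,3-oxazolidin-2-one | O=C(/C=C/C[C@@]1(C)C2=CCCC(C)(C)[C@@H]2CC[C@H]1C)N1[C@H](Cc2ccccc2)COC1=O | intermediate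
26 | (4R)-4-benzyl-3-{4-[(1R,2R,4aS)-1,2,5,5-tetramethyl-1,2,3,4,4a,5,6,7-octahydronaphthalen-1-yl]butanoyl}-1,3-oxazolidin-2-one | O=C(CCC[C@@]1(C)C2=CCCC(C)(C)[C@@H]2CC[C@H]1C)N1[C@H](Cc2ccccc2)COC1=O | intermediate
27 | sodium (Z)-enolate of imide 26 | [Na]O/C(=C\CC[C@@]1(C)C2=CCCC(C)(C)[C@@H]2CC[C@H]1C)N1[C@H](Cc2ccccc2)COC1=O | intermediate
28 | (4R)-4-benzyl-3-[(2S)-2-{2-[(1R,2R,4aS)-1,2,5,5-tetramethyl-1,2,3,4,4a,5,6,7-octahydronaphthalen-1-yl]ethyl}pent-4-enoyl]-1,3-oxazolidin-2-one | C=CC[C@H](CC[C@@]1(C)C2=CCCC(C)(C)[C@@H]2CC[C@H]1C)C(=O)N1[C@H](Cc2ccccc2)COC1=O | intermediate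
29 | (2S)-2-{2-[(1R,2R,4aS)-1,2,5,5-tetramethyl-1,2,3,4,4a,5,6,7-octahydronaphthalen-1-yl]ethyl}pent-4-en-1-ol | C=CC[C@H](CC[C@@]1(C)C2=CCCC(C)(C)[C@@H]2CC[C@H]1C)CO | intermediate
30 | 3-methylbutan-1-amine | CC(C)CCN | starting material
31 | 2,5-dimethoxy-2,5-dihydrofuran | COC1C=CC(OC)O1 | starting material
32 | 1-(3-methylbutyl)-1,5-dihydro-2H-pyrrol-2-one | CC(C)CCN1CC=CC1=O | intermediate
33 | trans-3,4-dibromo-1-(3-methylbutyl)pyrrolidin-2-one (racemic) | CC(C)CCN1CC(Br)C(Br)C1=O | intermediate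
34 | 3-bromo-1-(3-methylbutyl)-1,5-dihydro-2H-pyrrol-2-one | CC(C)CCN1CC=C(Br)C1=O | intermediate
35 | 5-(9-borabicyclo[3.3.1]nonan-9-yl) derivative of alcohol 29 (alkene hydroborated at the terminal carbon), held as its O-(9-borabicyclo[3.3.1]nonan-9-yl) borinate | C(CC[C@H](CC[C@@]1(C)C2=CCCC(C)(C)[C@@H]2CC[C@H]1C)COB1C2CCCC1CCC2)B1C2CCCC1CCC2 | intermediate
36 | 3-{(4R)-4-(hydroxymethyl)-6-[(1R,2R,4aS)-1,2,5,5-tetramethyl-1,2,3,4,4a,5,6,7-octahydronaphthalen-1-yl]hexyl}-1-(3-methylbutyl)-1,5-dihydro-2H-pyrrol-2-one | CC(C)CCN1CC=C(CCC[C@H](CC[C@@]2(C)C3=CCCC(C)(C)[C@@H]3CC[C@H]2C)CO)C1=O | intermediate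
37 | pyridinium salt of sulfate 38 | CC(C)CCN1CC=C(CCC[C@H](CC[C@@]2(C)C3=CCCC(C)(C)[C@@H]3CC[C@H]2C)COS(=O)(=O)[O-])C1=O.c1cc[nH+]cc1 | intermediate
38 | (2R)-2-{2-[(1R,2R,4aS)-1,2,5,5-tetramethyl-1,2,3,4,4a,5,6,7-octahydronaphthalen-1-yl]ethyl}-5-[1-(3-methylbutyl)-2-oxo-2,5-dihydro-1H-pyrrol-3-yl]pentyl hydrogen sulfate | CC(C)CCN1CC=C(CCC[C@H](CC[C@@]2(C)C3=CCCC(C)(C)[C@@H]3CC[C@H]2C)COS(=O)(=O)O)C1=O | target

Total step count: 18 steps. Longest linear sequence: 15 steps (steps 1–9, 11–14, 17 and 18); steps 10, 15 and 16 prepare the two side reagents.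

Steps most likely to fail

Step 6. The silyl ketene acetal may ionise at the allylic C1–O bond or be C-silylated or hydrolysed before the strained boat-like shift takes place, so that elimination or recovered lactone replaces rearrangement. The fallback moves the same bond construction to the aldehyde oxidation level: lactone 13 is reduced with DIBAL-H (toluene, −78 °C) to the lactol (6R)-6-[(5R,6R)-6-allyl-5,6-dimethylcyclohex-1-en-1-yl]-3-methyloxan-2-ol F1, which is dehydrated with MsCl/Et3N (CH2Cl2, −20 → 40 °C) to the cyclic enol ether (2R)-2-[(5R,6R)-6-allyl-5,6-dimethylcyclohex-1-en-1-yl]-5-methyl-3,4-dihydro-2H-pyran F2. Heating F2 in degassed decalin at about 200 °C in base-washed glass should bring about the thermal Claisen rearrangement of this 2-alkenyl dihydropyran through the same bicyclic transition state, giving aldehyde 18 directly. The route is rejoined at 18, so steps 7 and 8 are not needed.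

Step 2. The small methyl Grignard reagent may be transferred with poor facial discrimination, and proton exchange of the magnesium enolate before C-methylation may erode regio- and stereocontrol at C9. The fallback separates the two events: from enone 3, addition of Me2Zn catalysed by Cu(OTf)2 and a chiral phosphoramidite (toluene, −30 °C) with TMSOTf trapping gives the silyl enol ether {[(3R)-2-allyl-3-methylcyclohex-1-en-1-yl]oxy}trimethylsilane F3, which is isolated. MeLi (THF, 0 °C) then releases the regio-defined lithium enolate, and methylation with MeI in THF/DMPU at −78 °C returns to ketone 5.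

Step 4. Dianion formation from the hindered hydrazone may be incomplete, the vinyllithium may be protonated, and the anhydride may suffer double addition or attack at the methyl-bearing carbonyl. The fallback avoids the organolithium: ketone 5 is converted with KHMDS and PhNTf2 (THF, −78 °C) into the enol triflate (5R,6R)-6-allyl-5,6-dimethylcyclohex-1-en-1-yl trifluoromethanesulfonate F4. Carbonylative B-alkyl Suzuki–Miyaura coupling of F4 under CO (1 atm; PdCl2(dppf), K3PO4, DMF/THF, 50 °C) with the alkylborane methyl 4-(9-borabicyclo[3.3.1]nonan-9-yl)-2-methylbutanoate F5, made from methyl 2-methylbut-3-enoate and 9-BBN-H, should give keto ester 11, where the route is rejoined.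

Further compounds
F1 | step 6 | (6R)-6-[(5R,6R)-6-allyl-5,6-dimethylcyclohex-1-en-1-yl]-3-methyloxan-2-ol | C=CC[C@@]1(C)C([C@H]2CCC(C)C(O)O2)=CCC[C@H]1C
F2 | step 6 | (2R)-2-[(5R,6R)-6-allyl-5,6-dimethylcyclohex-1-en-1-yl]-5-methyl-3,4-dihydro-2H-pyran | C=CC[C@@]1(C)C([C@H]2CCC(C)=CO2)=CCC[C@H]1C
F3 | step 2 | {[(3R)-2-allyl-3-methylcyclohex-1-en-1-yl]oxy}trimethylsilane | C=CCC1=C(O[Si](C)(C)C)CCC[C@H]1C
F4 | step 4 | (5R,6R)-6-allyl-5,6-dimethylcyclohex-1-en-1-yl trifluoromethanesulfonate | C=CC[C@@]1(C)C(OS(=O)(=O)C(F)(F)F)=CCC[C@H]1C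
F5 | step 4 | methyl 4-(9-borabicyclo[3.3.1]nonan-9-yl)-2-methylbutanoate | COC(=O)C(C)CCB1C2CCCC1CCC2
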